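The route rests on unzipping the decalin. Cutting C4–C5 and C9–C10 and sending the C19 and C20 methyls back to C4 and C10 turns rings A and B into a linear C20 chain. In the forward sense a class 2 diterpene cyclase folds (E,E,E)-geranylgeranyl diphosphate, closes both rings, relays two hydrides and two methyls, and ends with the C3=C4 alkene, all in one operation. The step exploits the trans-fused rings A and B of the target, whose quaternary C5 and C9 each carry a methyl and flank H-C10. C5, C9 and C10 survive to the target; C8 is later flattened to C8=C17. The precursor is an achiral, acyclic all-E tetraene diphosphate.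

Key step: step 3

Numbering: clerodane numbering throughout (decalin C1–C10, chain C11–C16, C17 on C8, C18 on C4, C19 on C5, C20 on C9). α is the face of C19 and C20; β is the face of H-10.
Structure check: the target is (1R,5R,6R,9R,10R,12R,13R), with a 1β-ester, 6α-OH, a C7 ketone and two exocyclic methylenes (C4=C18, C8=C17). C17 carries no oxygen, so C8/C17 need a dehydrogenation, and the C8 centre made by the cyclase is spent. Diphosphate 4 is 5R,8R,9S,10R, and its C5, C9 and C10 map onto the target unchanged.
Design remark: the cyclase substrate stays unoxygenated, because oxygen at the future C1, C6, C7 or C12 would sit beside cationic centres of the relay. The 3-ene it delivers is then used as the handle for C2 and C1.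
Assumption: the (S)-SEGPHOS iridium catalyst of step 19 is taken to add to the Si face of aldehyde 27 (12R,13R). If a model aldehyde shows the opposite sense, the (R)-ligand is used and nothing else changes.
Remark: diphosphates 3 and 4 are handled as ammonium salts and drawn as free acids.

Step 1
Reactants: 1 (E,E,E)-geranylgeraniol
Product: 2 (E,E,E)-geranylgeranyl chloride
Conditions: NCS, Me2S, CH2Cl2, −30 to 0 °C
Reagents that add atoms: N-chlorosuccinimide, O=C1CCC(=O)N1Cl
Why: Corey–Kim chlorination passes through an alkoxysulfonium salt that chloride opens by SN2 at the primary allylic carbon under neutral conditions, so neither allylic transposition nor E/Z scrambling is expected.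

Step 2
Reactants: 2 geranylgeranyl chloride
Product: 3 (E,E,E)-geranylgeranyl diphosphate
Conditions: (n-Bu4N)3HP2O7, MeCN, rt; Dowex 50W (NH4+ form); cellulose chromatography
Reagents that add atoms: tris(tetrabutylammonium) hydrogen diphosphate, CCCC[N+](CCCC)(CCCC)CCCC.CCCC[N+](CCCC)(CCCC)CCCC.CCCC[N+](CCCC)(CCCC)CCCC.OP(=O)([O-])OP(=O)([O-])[O-]
Why: SN2 displacement of the primary allylic chloride by the diphosphate trianion is the standard chemical diphosphorylation of prenyl alcohols and leaves the three E alkenes untouched.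

Step 3
Reactants: 3 geranylgeranyl diphosphate
Product: 4 (−)-kolavenyl diphosphate
Conditions: recombinant (−)-kolavenyl diphosphate synthase (class 2 diterpene cyclase, His6 tag, from E. coli), HEPES pH 7.2, KCl, MgCl2, DTT, glycerol, 30 °C
Reagents that add atoms: none
Why: The acidic aspartate of the DXDD motif protonates the terminal alkene at C3; the C4 cation is attacked by the C5=C10 alkene (6-endo closure of ring A, bond C4–C5) and the C10 cation by the C8=C9 alkene (6-endo closure of ring B, bond C9–C10), each as an anti addition in a chair–chair fold, to give the labda-13-en-8-yl cation. Four suprafacial antiperiplanar 1,2-shifts follow (H9 to C8, the C10 methyl to C9, H5 to C10, one C4 methyl to C5), and loss of H3 from the C4 cation gives 4. The closest known reaction type is the protonation-initiated cationic polyene cyclisation with a Wagner–Meerwein relay, and this substrate–product pair is a native activity of plant kolavenyl diphosphate synthases. All four new centres come from the fold that the pocket imposes on the achiral chain and from the anti geometry of every shift (H on C8 β, 8R; C20 on C9 α, 9S; H on C10 β, 10R; C19 on C5 α, 5R), while the E geometry of the reacting alkenes becomes the trans ring fusion. The step needs chemoselectivity for the full relay over early proton loss or water capture, and regioselectivity for H3 over H18 at the end; both are secured by the dry pocket and the position of its single terminal base, not by the substrate. Simple acids in a flask would quench the cascade at the bicyclic labdadienyl stage, so the protein is the reagent of choice.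

Step 4
Reactants: 4 (−)-kolavenyl diphosphate
Product: 5 (−)-kolavenol
Conditions: calf intestinal alkaline phosphatase, Tris pH 8.5, MgCl2, 37 °C; pentane extraction
Reagents that add atoms: none
Why: Enzymatic hydrolysis of the P–O bonds at mild pH frees the allylic alcohol without the ionisation and allylic transposition that acid hydrolysis of an allylic diphosphate would bring, and no stereocentre is touched.

Step 5
Reactants: 5 (−)-kolavenol
Product: 6 kolavenyl pivalate
Conditions: PivCl, pyridine, DMAP (cat.), CH2Cl2, 0 °C to rt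
Reagents that add atoms: pivaloyl chloride, CC(C)(C)C(=O)Cl
Why: Simple acylation gives an ester without α-hydrogen that should survive the strong base of step 7 and, as an allylic ester, lowers the reactivity of C13=C14 in step 6.

Step 6
Reactants: 6 kolavenyl pivalate
Product: 7 2-oxokolavenyl pivalate
Conditions: Rh2(cap)4 (1 mol %, cap = caprolactamate), t-BuOOH (70% aq.), DCE, 40 °C
Reagents that add atoms: tert-butyl hydroperoxide, CC(C)(C)OO
Why: Allylic C–H oxidation by tert-butylperoxyl radicals should take the ring methylene C2, whose axial C–H overlaps with the electron-rich C3=C4 bond (C5 is quaternary and offers no hydrogen), while C13=C14 is deactivated by its allylic ester.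

Step 7
Reactants: 7 2-oxokolavenyl pivalate
Product: 9 1β-hydroxy-2-oxokolavenyl pivalate, via potassium dienolate 8 (not isolated)
Conditions: KHMDS, THF, −78 °C; then 2-(phenylsulfonyl)-3-phenyloxaziridine, −78 °C; NH4Cl quench
Reagents that add atoms: 2-(phenylsulfonyl)-3-phenyloxaziridine, O=S(=O)(c1ccccc1)N1OC1c1ccccc1
Why: Kinetic α'-deprotonation of the enone at C1 gives the cross-conjugated dienolate 8, and oxygen transfer (Davis hydroxylation) should come from the β face because the α face of C1 is closed by the syn-axial C19 and C20 methyls, which sets the equatorial 1β-OH (also the more stable epimer).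

Step 8
Reactants: 9 1β-hydroxy-2-oxokolavenyl pivalate; 10 isobutyryl chloride
Product: 11 1β-isobutyryloxy-2-oxokolavenyl pivalate
Conditions: pyridine, DMAP, CH2Cl2, rt
Reagents that add atoms: none
Why: DMAP-catalysed acylation of the hindered equatorial alcohol installs the final C1 ester early, where it stops ketol isomerisation and later screens and deactivates C10–H.

Step 9
Reactants: 11 1β-isobutyryloxy-2-oxokolavenyl pivalate
Product: 13 C12 tetramethylpiperidinyl ether of the tetranor enone, via methoxy hydroperoxide 12 (not isolated)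
Conditions: O3 (1 equiv), MeOH, −78 °C; then TEMPO, FeSO4·7H2O, −78 °C to rt
Reagents that add atoms: TEMPO, CC1(C)CCCC(C)(C)N1[O]; ozone, [O-][O+]=O, and methanol, CO (both kept only in 12)
Why: Ozone should attack only C13=C14 (the ring alkene is a deactivated enone), methanol traps the ketone oxide on C13 as 12, and reduction by divalent iron gives an alkoxyl radical whose β-scission expels methyl acetate and leaves the primary C12 radical for capture by TEMPO (dealkenylative aminoxylation).

Step 10
Reactants: 13 C12 tetramethylpiperidinyl ether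
Product: 14 12-hydroxy-1β-isobutyryloxy-13,14,15,16-tetranorclerod-3-en-2-one
Conditions: Zn, AcOH–THF–H2O, 45 °C
Reagents that add atoms: none
Why: Zinc in acetic acid reduces the N–O bond of the alkoxyamine, and the 1β-acyloxy group should stay because it lies equatorial, near the nodal plane of the C2 carbonyl, and is badly aligned for reductive α-cleavage.

Step 11
Reactants: 14 12-hydroxy tetranor enone
Product: 16 8β,12-epoxy-1β-isobutyryloxy-13,14,15,16-tetranorclerod-3-en-2-one, via hypoiodite 15 (not isolated)
Conditions: PhI(OAc)2, I2, cyclohexane–CH2Cl2, tungsten lamp, 25 °C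
Reagents that add atoms: none
Why: In the Suárez hypoiodite reaction, homolysis of O–I gives the C12 alkoxyl radical, whose six-membered 1,5-hydrogen shift should take the axial 8β-H (C10–H, the only other tertiary δ-hydrogen, is deactivated and screened by the 1β-ester, and C20 lies on the far α face), and the oxidised C8 is closed by O12 on the β face with retention.

Step 12
Reactants: 16 8β,12-epoxide
Product: 17 12-acetoxy-1β-isobutyryloxy-13,14,15,16-tetranorcleroda-3,7-dien-2-one
Conditions: FeCl3 (0.2 equiv), Ac2O, 0 °C to rt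
Reagents that add atoms: acetic anhydride, CC(=O)OC(C)=O
Why: In this Lewis-acid acetolysis of a tertiary alkyl ether, O-acylation makes the tertiary C8–O bond ionise and E1 proton loss under equilibrating conditions should give the trisubstituted C7=C8 alkene (C9 has no hydrogen), while O12 emerges protected as the primary acetate and the C8 centre is erased as planned.

Step 13
Reactants: 17 3,7-dien-2-one
Product: 18 12-acetoxy-1β-isobutyryloxy-13,14,15,16-tetranorcleroda-3,7-diene-2,6-dione
Conditions: Rh2(cap)4 (1 mol %), t-BuOOH (70% aq.), DCE, 40 °C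
Reagents that add atoms: tert-butyl hydroperoxide, CC(C)(C)OO
Why: The same peroxyl-radical allylic oxidation should now take the axial 6β-H on the open β face next to the only electron-rich alkene, since C3=C4 is masked as an enone.

Step 14
Reactants: 18 2,6-dione
Product: 19 C2 ethylene dithioketal of 18
Conditions: HSCH2CH2SH, BF3·OEt2, CH2Cl2, −20 to 0 °C
Reagents that add atoms: ethane-1,2-dithiol, SCCS
Why: Lewis-acid thioketalisation should pick the C2 carbonyl because the C6 carbonyl is neopentyl (next to quaternary C5 and crowded by C18), and enone thioketals of this kind keep the double bond in place.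

Step 15
Reactants: 19 C2 dithioketal
Product: 20 12-acetoxy-1β-isobutyryloxy-13,14,15,16-tetranorcleroda-3,7-dien-6-one
Conditions: Raney Ni (W-2, acetone-deactivated), EtOH, rt
Reagents that add atoms: none
Why: Mozingo desulfurisation replaces both C–S bonds by C–H, and the hindered trisubstituted C3=C4 bond and the β,β-disubstituted C7=C8 enone should resist the deactivated catalyst.

Step 16
Reactants: 20 3,7-dien-6-one
Product: 21 18-hydroxy derivative of 20
Conditions: SeO2 (0.5 equiv), t-BuOOH, CH2Cl2, 0 °C to rt
Reagents that add atoms: selenium dioxide, O=[Se]=O (oxygen carrier); tert-butyl hydroperoxide, CC(C)(C)OO (terminal oxidant)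
Why: SeO2 allylic hydroxylation (ene reaction, then 2,3-sigmatropic shift) goes to a substituent of the more substituted alkene carbon C4, where only the C18 methyl has hydrogen, and the C7=C8 enone is too electron-poor for the ene step.

Step 17
Reactants: 21 18-hydroxy compound
Product: 24 12-acetoxy-1β-isobutyryloxy-13,14,15,16-tetranorcleroda-4(18),7-dien-6-one, via sulfonylhydrazine 22 (not isolated), via allylic diazene 23 (not isolated)
Conditions: o-nitrobenzenesulfonylhydrazide, PPh3, DEAD, THF, −30 °C to rt
Reagents that add atoms: none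
Why: In the Myers reductive allylic transposition, Mitsunobu displacement of the primary allylic alcohol gives 22, loss of sulfinic acid gives diazene 23, and its retro-ene loss of N2 delivers hydrogen to C3 and moves the alkene to C4=C18.

Step 18
Reactants: 24 12-acetate
Product: 25 12-hydroxy-1β-isobutyryloxy-13,14,15,16-tetranorcleroda-4(18),7-dien-6-one
Conditions: K2CO3 (0.2 equiv), MeOH, 0 °C
Reagents that add atoms: none
Why: Base-catalysed transesterification removes the unhindered primary acetate much faster than the α-branched ester on the crowded secondary C1 oxygen.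

Step 19
Reactants: 25 12-alcohol; 26 4-vinyl-1,3-dioxolan-2-one
Product: 28 (12R,13R)-12,16-dihydroxy-1β-isobutyryloxycleroda-4(18),7,14-trien-6-one, via aldehyde 27 (not isolated)
Conditions: [Ir(cod)Cl]2 (2.5 mol %), (S)-SEGPHOS (5 mol %), 4-cyano-3-nitrobenzoic acid (10 mol %), K3PO4 (10 mol %), THF, 90 °C
Reagents that add atoms: none
Why: In this iridium-catalysed transfer-hydrogenative carbonyl (hydroxymethyl)allylation (Krische type), dehydrogenation of 25 gives 27, ionisation and decarboxylation of 26 give an (E)-σ-allyliridium species, and addition through a closed chair transition state gives the anti diol, so the ligand rather than the remote decalin sets C12 (Si face, 12R) and with it C13 (13R).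

Step 20
Reactants: 28 12,16-diol
Product: 29 16-O-TBS ether of 28
Conditions: TBSCl, imidazole, CH2Cl2, 0 °C
Reagents that add atoms: tert-butyldimethylsilyl chloride, CC(C)(C)[Si](C)(C)Cl
Why: Silylation is selective for the primary C16 alcohol over the flanked secondary C12 alcohol, which separates the two oxygens before the lactone is built.

Step 21
Reactants: 29 16-O-TBS ether; 30 tiglic acid
Product: 32 12-O-tiglate of 29, via mixed anhydride 31 (not isolated)
Conditions: 30, 2,4,6-trichlorobenzoyl chloride, Et3N, toluene, rt; then 29, DMAP, 40 °C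
Reagents that add atoms: none
Why: Yamaguchi esterification acylates hindered secondary alcohols with retention at C12 and without E/Z change of the tiglate, and the ester also prevents O12 from competing in the later lactonisation.

Step 22
Reactants: 32 12-O-tiglate
Product: 34 15-hydroxy compound, via pinacol boronate 33 (not isolated)
Conditions: Rh(PPh3)3Cl (2 mol %), pinacolborane, CH2Cl2, rt; then NaBO3·4H2O, THF–H2O
Reagents that add atoms: sodium perborate, [Na+].[Na+].O[B-]1(O)OO[B-](O)(O)OO1; pinacolborane, CC1(C)OBOC1(C)C (kept only in 33)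
Why: Rhodium-catalysed anti-Markovnikov hydroboration strongly prefers the monosubstituted C14=C15 vinyl group over the hindered 1,1-disubstituted C4=C18, the conjugated tiglate and the crowded enone, and perborate oxidises the C–B bond under mild conditions.

Step 23
Reactants: 34 15-hydroxy compound
Product: 37 (12R,13R)-1β-isobutyryloxy-6-oxo-12-tigloyloxycleroda-4(18),7-dien-15,16-olide, via silyl acid 35 (not isolated), via hydroxy acid 36 (not isolated)
Conditions: TEMPO (0.2 equiv), PhI(OAc)2 (2.5 equiv), MeCN–H2O, rt; then 48% aq. HF, 0 °C to rt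
Reagents that add atoms: water, O (second oxygen of acid 35, one carboxyl oxygen leaves again on ring closure)
Why: Oxoammonium oxidation takes the primary alcohol to the acid, and acidic desilylation frees O16, which closes the five-membered lactone at once, the only possible ring because O12 is acylated, with C13 untouched.

Step 24
Reactants: 37 6-oxo lactone
Product: 38 6α-hydroxy-7-ene lactone
Conditions: NaBH4, CeCl3·7H2O, MeOH, −20 to 0 °C
Reagents that add atoms: none
Why: Luche 1,2-reduction delivers hydride to C6 from the open β face, because the α face is covered by the axial C19 methyl on the neighbouring C5, which sets the equatorial 6α-OH and leaves esters and lactone alone.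

Step 25
Reactants: 38 6α-hydroxy-7-ene lactone
Product: 40 6α,7β-dihydroxy-4(18),8(17)-diene lactone, via allylic hydroperoxide 39 (not isolated)
Conditions: O2, tetraphenylporphyrin (cat.), white LED, CH2Cl2, 0 °C; then PPh3
Reagents that add atoms: dioxygen, O=O
Why: In the Schenck ene reaction, singlet oxygen should approach the only trisubstituted alkene from the β face (the α face is blocked by C19 and C20), bond to C7 rather than to C8 beside quaternary C9, and take hydrogen from the C17 methyl geminal to that bulky carbon, which creates C8=C17 and a 7β-hydroperoxide that PPh3 reduces.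

Step 26
Reactants: 40 6α,7β-diol
Product: 41 target CNP0148909.1
Conditions: MnO2 (activated, excess), CH2Cl2, rt
Reagents that add atoms: none
Why: MnO2 oxidises only the allylic 7β-alcohol, whose axial C7–H overlaps with C8=C17, under neutral conditions that should neither epimerise C6 nor tautomerise the α-ketol to the diosphenol.

Compound list
1 | (2E,6E,10E)-geranylgeraniol | CC(C)=CCC/C(C)=C/CC/C(C)=C/CC/C(C)=C/CO | starting material
2 | (2E,6E,10E)-geranylgeranyl chloride | CC(C)=CCC/C(C)=C/CC/C(C)=C/CC/C(C)=C/CCl | intermediate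
3 | (E,E,E)-geranylgeranyl diphosphate (free-acid form) | CC(C)=CCC/C(C)=C/CC/C(C)=C/CC/C(C)=C/COP(=O)(O)OP(=O)(O)O | intermediate
4 | (−)-kolavenyl diphosphate, (5R,8R,9S,10R)-cleroda-3,13E-dien-15-yl diphosphate (free-acid form) | CC1=CCC[C@H]2[C@@]1(C)CC[C@@H](C)[C@]2(C)CC/C(C)=C/COP(=O)(O)OP(=O)(O)O | intermediate
5 | (−)-kolavenol, (5R,8R,9S,10R)-cleroda-3,13E-dien-15-ol | CC1=CCC[C@H]2[C@@]1(C)CC[C@@H](C)[C@]2(C)CC/C(C)=C/CO | intermediate
6 | kolavenyl pivalate | CC1=CCC[C@H]2[C@@]1(C)CC[C@@H](C)[C@]2(C)CC/C(C)=C/COC(=O)C(C)(C)C | intermediate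
7 | 2-oxokolavenyl pivalate (3-en-2-one) | CC1=CC(=O)C[C@H]2[C@@]1(C)CC[C@@H](C)[C@]2(C)CC/C(C)=C/COC(=O)C(C)(C)C | intermediate
8 | potassium 1,3-dien-2-olate of 7 | [K+].CC1=CC([O-])=C[C@H]2[C@@]1(C)CC[C@@H](C)[C@]2(C)CC/C(C)=C/COC(=O)C(C)(C)C | intermediate
9 | 1β-hydroxy-2-oxokolavenyl pivalate | CC1=CC(=O)[C@@H](O)[C@H]2[C@@]1(C)CC[C@@H](C)[C@]2(C)CC/C(C)=C/COC(=O)C(C)(C)C | intermediate
10 | isobutyryl chloride | CC(C)C(=O)Cl | starting material
11 | 1β-isobutyryloxy-2-oxokolavenyl pivalate | CC1=CC(=O)[C@@H](OC(=O)C(C)C)[C@H]2[C@@]1(C)CC[C@@H](C)[C@]2(C)CC/C(C)=C/COC(=O)C(C)(C)C | intermediate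
12 | 13-hydroperoxy-13-methoxy-14,15-dinor derivative of 11 (both C13 epimers) | CC1=CC(=O)[C@@H](OC(=O)C(C)C)[C@H]2[C@@]1(C)CC[C@@H](C)[C@]2(C)CCC(C)(OC)OO | intermediate
13 | 1β-isobutyryloxy-12-(2,2,6,6-tetramethylpiperidin-1-yl)oxy-13,14,15,16-tetranorclerod-3-en-2-one | CC1=CC(=O)[C@@H](OC(=O)C(C)C)[C@H]2[C@@]1(C)CC[C@@H](C)[C@]2(C)CCON1C(C)(C)CCCC1(C)C | intermediate
14 | 12-hydroxy-1β-isobutyryloxy-13,14,15,16-tetranorclerod-3-en-2-one | CC1=CC(=O)[C@@H](OC(=O)C(C)C)[C@H]2[C@@]1(C)CC[C@@H](C)[C@]2(C)CCO | intermediate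
15 | 12-hypoiodite of 14 | CC1=CC(=O)[C@@H](OC(=O)C(C)C)[C@H]2[C@@]1(C)CC[C@@H](C)[C@]2(C)CCOI | intermediate
16 | 8β,12-epoxy-1β-isobutyryloxy-13,14,15,16-tetranorclerod-3-en-2-one (C17 methyl α) | CC1=CC(=O)[C@@H](OC(=O)C(C)C)[C@H]2[C@@]1(C)CC[C@@]3(C)[C@]2(C)CCO3 | intermediate
17 | 12-acetoxy-1β-isobutyryloxy-13,14,15,16-tetranorcleroda-3,7-dien-2-one | CC1=CC(=O)[C@@H](OC(=O)C(C)C)[C@H]2[C@@]1(C)CC=C(C)[C@]2(C)CCOC(C)=O | intermediate
18 | 12-acetoxy-1β-isobutyryloxy-13,14,15,16-tetranorcleroda-3,7-diene-2,6-dione | CC1=CC(=O)[C@@H](OC(=O)C(C)C)[C@H]2[C@@]1(C)C(=O)C=C(C)[C@]2(C)CCOC(C)=O | intermediate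
19 | C2 ethylene dithioketal of 18 | CC1=CC3(SCCS3)[C@@H](OC(=O)C(C)C)[C@H]2[C@@]1(C)C(=O)C=C(C)[C@]2(C)CCOC(C)=O | intermediate
20 | 12-acetoxy-1β-isobutyryloxy-13,14,15,16-tetranorcleroda-3,7-dien-6-one | CC1=CC[C@@H](OC(=O)C(C)C)[C@H]2[C@@]1(C)C(=O)C=C(C)[C@]2(C)CCOC(C)=O | intermediate
21 | 18-hydroxy derivative of 20 | OCC1=CC[C@@H](OC(=O)C(C)C)[C@H]2[C@@]1(C)C(=O)C=C(C)[C@]2(C)CCOC(C)=O | intermediate
22 | N-(C18-allyl)-N-(2-nitrophenylsulfonyl)hydrazine from 21 | NN(CC1=CC[C@@H](OC(=O)C(C)C)[C@H]2[C@@]1(C)C(=O)C=C(C)[C@]2(C)CCOC(C)=O)S(=O)(=O)c1ccccc1[N+](=O)[O-] | intermediate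
23 | C18 monoalkyl diazene | N=NCC1=CC[C@@H](OC(=O)C(C)C)[C@H]2[C@@]1(C)C(=O)C=C(C)[C@]2(C)CCOC(C)=O | intermediate
24 | 12-acetoxy-1β-isobutyryloxy-13,14,15,16-tetranorcleroda-4(18),7-dien-6-one | C=C1CC[C@@H](OC(=O)C(C)C)[C@H]2[C@@]1(C)C(=O)C=C(C)[C@]2(C)CCOC(C)=O | intermediate
25 | 12-hydroxy-1β-isobutyryloxy-13,14,15,16-tetranorcleroda-4(18),7-dien-6-one | C=C1CC[C@@H](OC(=O)C(C)C)[C@H]2[C@@]1(C)C(=O)C=C(C)[C@]2(C)CCO | intermediate
26 | 4-vinyl-1,3-dioxolan-2-one (racemic) | C=CC1COC(=O)O1 | starting material
27 | 12-aldehyde from 25 | C=C1CC[C@@H](OC(=O)C(C)C)[C@H]2[C@@]1(C)C(=O)C=C(C)[C@]2(C)CC=O | intermediate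
28 | (12R,13R)-12,16-dihydroxy-1β-isobutyryloxycleroda-4(18),7,14-trien-6-one | C=C1CC[C@@H](OC(=O)C(C)C)[C@H]2[C@@]1(C)C(=O)C=C(C)[C@]2(C)C[C@@H](O)[C@@H](CO)C=C | intermediate
29 | 16-O-TBS ether of 28 | C=C1CC[C@@H](OC(=O)C(C)C)[C@H]2[C@@]1(C)C(=O)C=C(C)[C@]2(C)C[C@@H](O)[C@@H](CO[Si](C)(C)C(C)(C)C)C=C | intermediate
30 | tiglic acid | C/C=C(\C)C(=O)O | starting material
31 | tiglic 2,4,6-trichlorobenzoic anhydride | C/C=C(\C)C(=O)OC(=O)c1c(Cl)cc(Cl)cc1Cl | intermediate
32 | 12-O-tiglate of 29 | C=C1CC[C@@H](OC(=O)C(C)C)[C@H]2[C@@]1(C)C(=O)C=C(C)[C@]2(C)C[C@@H](OC(=O)/C(C)=C/C)[C@@H](CO[Si](C)(C)C(C)(C)C)C=C | intermediate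
33 | C15 pinacol boronate from 32 | C=C1CC[C@@H](OC(=O)C(C)C)[C@H]2[C@@]1(C)C(=O)C=C(C)[C@]2(C)C[C@@H](OC(=O)/C(C)=C/C)[C@@H](CO[Si](C)(C)C(C)(C)C)CCB1OC(C)(C)C(C)(C)O1 | intermediate
34 | 15-hydroxy-16-OTBS-12-tiglate | C=C1CC[C@@H](OC(=O)C(C)C)[C@H]2[C@@]1(C)C(=O)C=C(C)[C@]2(C)C[C@@H](OC(=O)/C(C)=C/C)[C@@H](CO[Si](C)(C)C(C)(C)C)CCO | intermediate
35 | 15-oic acid (16-OTBS) | C=C1CC[C@@H](OC(=O)C(C)C)[C@H]2[C@@]1(C)C(=O)C=C(C)[C@]2(C)C[C@@H](OC(=O)/C(C)=C/C)[C@@H](CO[Si](C)(C)C(C)(C)C)CC(=O)O | intermediate
36 | 16-hydroxy-15-oic acid | C=C1CC[C@@H](OC(=O)C(C)C)[C@H]2[C@@]1(C)C(=O)C=C(C)[C@]2(C)C[C@@H](OC(=O)/C(C)=C/C)[C@@H](CO)CC(=O)O | intermediate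
37 | (12R,13R)-1β-isobutyryloxy-6-oxo-12-tigloyloxycleroda-4(18),7-dien-15,16-olide | C=C1CC[C@@H](OC(=O)C(C)C)[C@H]2[C@@]1(C)C(=O)C=C(C)[C@]2(C)C[C@@H](OC(=O)/C(C)=C/C)[C@H]1COC(=O)C1 | intermediate
38 | (12R,13R)-6α-hydroxy-1β-isobutyryloxy-12-tigloyloxycleroda-4(18),7-dien-15,16-olide | C=C1CC[C@@H](OC(=O)C(C)C)[C@H]2[C@@]1(C)[C@@H](O)C=C(C)[C@]2(C)C[C@@H](OC(=O)/C(C)=C/C)[C@H]1COC(=O)C1 | intermediate
39 | 7β-hydroperoxy-6α-hydroxy-4(18),8(17)-diene lactone | C=C1CC[C@@H](OC(=O)C(C)C)[C@H]2[C@@]1(C)[C@@H](O)[C@H](OO)C(=C)[C@]2(C)C[C@@H](OC(=O)/C(C)=C/C)[C@H]1COC(=O)C1 | intermediate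
40 | 6α,7β-dihydroxy-4(18),8(17)-diene lactone | C=C1CC[C@@H](OC(=O)C(C)C)[C@H]2[C@@]1(C)[C@@H](O)[C@H](O)C(=C)[C@]2(C)C[C@@H](OC(=O)/C(C)=C/C)[C@H]1COC(=O)C1 | intermediate
41 | CNP0148909.1, (1R,5R,6R,9R,10R,12R,13R)-6-hydroxy-1-isobutyryloxy-7-oxo-12-tigloyloxycleroda-4(18),8(17)-dien-15,16-olide | C=C1CC[C@@H](OC(=O)C(C)C)[C@H]2[C@@]1(C)[C@@H](O)C(=O)C(=C)[C@]2(C)C[C@@H](OC(=O)/C(C)=C/C)[C@H]1COC(=O)C1 | target

Total step count: 26. Longest linear sequence: 26 steps (1 to 41); compounds 10, 26 and 30 enter as bought.

Steps most likely to fail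

Step 11. The C12 alkoxyl radical may abstract hydrogen at C10–H or at the C20 methyl instead of C8–H, or it may be lost by β-scission or over-oxidation to the aldehyde. The fallback sets out from 14 and returns at 17. It replaces the intramolecular radical relay by an intermolecular, electronically steered C–H hydroxylation. Alcohol 14 is acetylated (Ac2O, pyridine) to the 12-acetate F1. Methyl(trifluoromethyl)dioxirane in CH2Cl2 at −20 °C should then insert oxygen with retention into C8–H, the one tertiary C–H that is remote from every electron-withdrawing group, to give the 8β-hydroxy acetate F2. SOCl2 in pyridine at 0 °C removes the axial 8β-OH together with the antiperiplanar axial 7α-H (E2) and gives 17.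

Step 12. The C8 cation may undergo a 1,2-shift of the axial C20 methyl from C9 (skeletal rearrangement). Proton loss may also stop at the exocyclic alkene, or the ring A enone may be enol-acetylated. The fallback sets out from 14 and returns at 17, and it avoids any cation. Alcohol 14 is converted (NOCl, pyridine) into the nitrite ester F3. Irradiation at 365–390 nm in benzene–pyridine with Cu(OAc)2 gives the same alkoxyl radical and 1,5-hydrogen shift, and divalent copper takes the C8 radical to the alkene by oxidative elimination, which should give mainly the exocyclic 8(17)-en-12-ol F4. Acetylation gives the exocyclic alkene acetate F5. A radical hydrogen-atom-transfer isomerisation then moves the double bond to the more stable C7=C8 position of 17. This uses Co(salen)Cl (cat., salen = N,N'-bis(3,5-di-tert-butylsalicylidene)ethane-1,2-diamine dianion) and PhSiH3 (cat.) in benzene at rt.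

Step 7. Removal of the axial 1α-H, which sits between the C19 and C20 methyls, may be slow. In that case γ-deprotonation at C18 and oxidation at C3 would compete. The fallback sets out from 7 and returns at 11. It replaces enolate oxidation by the α'-acyloxylation of enones with trivalent manganese. Mn(OAc)3·2H2O and excess isobutyric acid in refluxing benzene with removal of water should enolise the metal-bound ketone toward C1 and transfer isobutyrate to the open β face, which gives 11 directly. This fallback makes no new compound (F0).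

Further compounds
F1 | step 11 | 12-acetoxy-1β-isobutyryloxy-13,14,15,16-tetranorclerod-3-en-2-one | CC1=CC(=O)[C@@H](OC(=O)C(C)C)[C@H]2[C@@]1(C)CC[C@@H](C)[C@]2(C)CCOC(C)=O
F2 | step 11 | 12-acetoxy-8β-hydroxy-1β-isobutyryloxy-13,14,15,16-tetranorclerod-3-en-2-one | CC1=CC(=O)[C@@H](OC(=O)C(C)C)[C@H]2[C@@]1(C)CC[C@@](O)(C)[C@]2(C)CCOC(C)=O
F3 | step 12 | 12-nitrite ester of 14 | CC1=CC(=O)[C@@H](OC(=O)C(C)C)[C@H]2[C@@]1(C)CC[C@@H](C)[C@]2(C)CCON=O
F4 | step 12 | 12-hydroxy-1β-isobutyryloxy-13,14,15,16-tetranorcleroda-3,8(17)-dien-2-one | CC1=CC(=O)[C@@H](OC(=O)C(C)C)[C@H]2[C@@]1(C)CCC(=C)[C@]2(C)CCO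
F5 | step 12 | 12-acetoxy-1β-isobutyryloxy-13,14,15,16-tetranorcleroda-3,8(17)-dien-2-one | CC1=CC(=O)[C@@H](OC(=O)C(C)C)[C@H]2[C@@]1(C)CCC(=C)[C@]2(C)CCOC(C)=O
F0 | step 7 | none | none
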